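**Assumption:** the (S)-configured biaryl bisphosphine in Step 14 is taken to give the (2S) product, by analogy with (S)-BINAP giving (S)-3-arylcyclohexanones. This sense of induction is not confirmed for chromones; check it by CD or chiral HPLC and use the (R)-ligand if it is reversed.

## Retrosynthetic overview

1. Kuwanon E comes from its tetra-MOM ether by a final global acetal cleavage.
2. The C2–C1' bond is disconnected to 5,7-bis(MOMO)chromone plus a 5-geranyl-2,4-bis(MOMO)phenylboronic acid; a Rh-catalysed asymmetric 1,4-addition joins them and sets C2 as (S).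
3. The chromone comes from resorcinol by meta C–H borylation/oxidation, ortho-formylation, ethynyl addition and oxidation/6-endo cyclisation.
4. The boronic acid comes from the same bis-MOM resorcinol by dibromination, then two sequential Br/Li exchanges (Cu-mediated geranylation, then borylation); geranyl bromide comes from prenyl bromide and TMS-propyne by Negishi carboalumination.
5. Ring order: both benzene rings are bought as resorcinol; the pyranone ring is the only ring built (Step 6) and becomes the chromanone in Step 14.

## Route

### Chromone fragment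

**Step 1**
Reactants: 1, resorcinol
Product: 2, 1,3-bis(methoxymethoxy)benzene
Conditions: MOMCl (2.4 equiv), i-Pr2NEt, CH2Cl2, 0 °C → rt
Reagents that add atoms: chloromethyl methyl ether, COCCl
Why: Phenoxide O-alkylation (Williamson-type acetal formation) protects both phenols as base-stable MOM ethers.

**Step 2**
Reactants: 2, 1,3-bis(methoxymethoxy)benzene
Product: 3, 2-[3,5-bis(methoxymethoxy)phenyl]-4,4,5,5-tetramethyl-1,3,2-dioxaborolane
Conditions: B2pin2 (0.6 equiv), [Ir(OMe)(cod)]2 (1.5 mol %), dtbpy (3 mol %), THF, 80 °C
Reagents that add atoms: bis(pinacolato)diboron, CC1(C)OB(OC1(C)C)B1OC(C)(C)C(C)(C)O1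
Why: Sterically controlled Ir-catalysed aromatic C–H borylation goes to C5, the only position not ortho to a substituent.

**Step 3**
Reactants: 3, aryl pinacol boronate
Product: 4, 3,5-bis(methoxymethoxy)phenol
Conditions: 30 % H2O2, aq. NaOH, THF, 0 °C → rt; Na2S2O3, then NH4Cl to pH 6
Reagents that add atoms: hydrogen peroxide, OO
Why: Boronate oxidation (B-to-O 1,2-aryl shift) gives the phenol under basic conditions that leave MOM ethers untouched.

**Step 4**
Reactants: 4, 3,5-bis(methoxymethoxy)phenol
Product: 5, 2-hydroxy-4,6-bis(methoxymethoxy)benzaldehyde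
Conditions: MgCl2 (2 equiv), Et3N (4 equiv), (CH2O)n (6 equiv), MeCN, reflux
Reagents that add atoms: paraformaldehyde (formaldehyde), C=O
Why: Magnesium-phenoxide-templated ortho-formylation (Casnati–Skattebøl) delivers the formyl group only ortho to the free OH, and the two ortho sites are equivalent.

**Step 5**
Reactants: 5, 2-hydroxy-4,6-bis(methoxymethoxy)benzaldehyde; 6, ethynylmagnesium bromide (3 equiv)
Product: 7, 1-[2-hydroxy-4,6-bis(methoxymethoxy)phenyl]prop-2-yn-1-ol (racemic, used crude)
Conditions: THF, 0 °C → rt; aq. NH4Cl
Reagents that add atoms: none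
Why: Grignard 1,2-addition to the aldehyde (one equivalent is consumed by the phenol); the carbinol centre is removed in the next step.

**Step 6**
Reactants: 7, propargylic alcohol
Product: 8, 5,7-bis(methoxymethoxy)-4H-chromen-4-one
Conditions: activated MnO2 (15 equiv), CH2Cl2, rt; filter; K2CO3 (0.3 equiv), acetone, rt
Reagents that add atoms: none
Why: Benzylic/propargylic oxidation gives the o-hydroxyaryl ynone, which closes by base-catalysed 6-endo-dig oxa-Michael addition at the unsubstituted alkyne terminus to form the pyranone ring without acid.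

### Geranyl fragment

**Step 7**
Reactants: 9, 1-(trimethylsilyl)propyne; 10, prenyl bromide (1-bromo-3-methylbut-2-ene)
Product: 11, trimethyl(6-methylhept-5-en-1-yn-1-yl)silane
Conditions: 9, n-BuLi, THF, −78 → −20 °C; then 10, −78 °C → rt
Reagents that add atoms: none
Why: The silyl-blocked propargyl anion is alkylated at carbon by the primary allylic bromide (SN2) to give the 1,5-enyne.

**Step 8**
Reactants: 11, silyl enyne
Product: 12, 6-methylhept-5-en-1-yne (volatile; isolate by careful distillation)
Conditions: K2CO3, MeOH, rt
Reagents that add atoms: none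
Why: Methanolysis cleaves the alkynyl C–Si bond (protodesilylation) to release the terminal alkyne.

**Step 9**
Reactants: 12, 6-methylhept-5-en-1-yne
Product: 13, geraniol, (2E)-3,7-dimethylocta-2,6-dien-1-ol
Conditions: Me3Al (2 equiv), Cp2ZrCl2 (25 mol %), CH2Cl2, rt; then n-BuLi, THF, −78 °C; (CH2O)n, → rt
Reagents that add atoms: trimethylaluminium, C[Al](C)C; paraformaldehyde (formaldehyde), C=O
Why: Negishi Zr-catalysed syn-methylalumination of the terminal alkyne fixes the (E)-trisubstituted alkene, and the derived alanate adds to formaldehyde with retention.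

**Step 10**
Reactants: 13, geraniol
Product: 14, geranyl bromide, (2E)-1-bromo-3,7-dimethylocta-2,6-diene (used immediately)
Conditions: PBr3 (0.4 equiv), cat. pyridine, Et2O, −10 → 0 °C
Reagents that add atoms: phosphorus tribromide, BrP(Br)Br
Why: SN2 displacement of the activated primary allylic alcohol at low temperature keeps the E geometry and avoids allylic transposition.

### Arylboronic acid fragment

**Step 11**
Reactants: 2, 1,3-bis(methoxymethoxy)benzene
Product: 15, 1,5-dibromo-2,4-bis(methoxymethoxy)benzene
Conditions: NBS (2.1 equiv), MeCN, 0 °C → rt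
Reagents that add atoms: N-bromosuccinimide, O=C1CCC(=O)N1Br
Why: Electrophilic aromatic bromination occurs at the two positions ortho/para to the alkoxy groups (C4, C6), while the hindered C2 stays free.

**Step 12**
Reactants: 15, dibromide; 14, geranyl bromide (1.2 equiv)
Product: 16, 1-bromo-5-[(2E)-3,7-dimethylocta-2,6-dien-1-yl]-2,4-bis(methoxymethoxy)benzene
Conditions: n-BuLi (1.05 equiv), THF, −78 °C; CuBr·SMe2 (1.1 equiv), −78 → −40 °C; then 14, −78 → 0 °C
Reagents that add atoms: none
Why: Mono bromine–lithium exchange, transmetalation to copper and allylic substitution at the unhindered α-carbon (SN2) attach the geranyl chain with its E alkene intact.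

**Step 13**
Reactants: 16, geranylated aryl bromide
Product: 17, {5-[(2E)-3,7-dimethylocta-2,6-dien-1-yl]-2,4-bis(methoxymethoxy)phenyl}boronic acid (used without chromatography)
Conditions: n-BuLi (1.1 equiv), THF, −78 °C; B(OMe)3 (2 equiv), −78 °C → rt; aq. NH4Cl
Reagents that add atoms: trimethyl borate, COB(OC)OC; water, O
Why: The second bromine–lithium exchange is much faster than any deprotonation at −78 °C, and borate trapping followed by mild hydrolysis gives the boronic acid.

### Coupling and end-game

**Step 14**
Reactants: 8, 5,7-bis(methoxymethoxy)chromone; 17, arylboronic acid (1.5 equiv)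
Product: 18, (2S)-2-{5-[(2E)-3,7-dimethylocta-2,6-dien-1-yl]-2,4-bis(methoxymethoxy)phenyl}-5,7-bis(methoxymethoxy)chroman-4-one
Conditions: [RhCl(C2H4)2]2 (2.5 mol %), (S)-MeO-F12-BIPHEP [(S)-6,6'-dimethoxy-2,2'-bis(bis(3,4,5-trifluorophenyl)phosphino)biphenyl] (5.5 mol %), aq. KOH (10 mol %), toluene/H2O 10:1, 30 °C
Reagents that add atoms: none
Why: Hayashi–Miyaura Rh-catalysed asymmetric 1,4-addition puts the aryl group on C2 of the chromone; the chiral bisphosphine selects the enone face and so sets C2 as (S), and the electron-poor ligand suppresses 1,2-addition to the product ketone.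

**Step 15**
Reactants: 18, tetra-MOM flavanone
Product: 19, Kuwanon E, (2S)-2-{5-[(2E)-3,7-dimethylocta-2,6-dien-1-yl]-2,4-dihydroxyphenyl}-5,7-dihydroxychroman-4-one
Conditions: HCl (1.25 M in MeOH), 35–40 °C, monitored; NaHCO3 quench
Reagents that add atoms: none
Why: Acid-catalysed acetal methanolysis removes all four MOM groups; the low temperature is chosen to limit C2 epimerisation and chroman formation from the geranyl alkene, but neither is guaranteed (see risks).

## Compound list

1 | resorcinol | Oc1cccc(O)c1 | starting material
2 | 1,3-bis(methoxymethoxy)benzene | COCOc1cccc(OCOC)c1 | intermediate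
3 | 2-[3,5-bis(methoxymethoxy)phenyl]-4,4,5,5-tetramethyl-1,3,2-dioxaborolane | COCOc1cc(OCOC)cc(c1)B1OC(C)(C)C(C)(C)O1 | intermediate
4 | 3,5-bis(methoxymethoxy)phenol | COCOc1cc(O)cc(OCOC)c1 | intermediate
5 | 2-hydroxy-4,6-bis(methoxymethoxy)benzaldehyde | COCOc1cc(O)c(C=O)c(OCOC)c1 | intermediate
6 | ethynylmagnesium bromide | C#C[Mg]Br | starting material
7 | 1-[2-hydroxy-4,6-bis(methoxymethoxy)phenyl]prop-2-yn-1-ol (racemic) | COCOc1cc(O)c(C(O)C#C)c(OCOC)c1 | intermediate
8 | 5,7-bis(methoxymethoxy)-4H-chromen-4-one | O=c1ccoc2cc(OCOC)cc(OCOC)c12 | intermediate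
9 | 1-(trimethylsilyl)propyne | CC#C[Si](C)(C)C | starting material
10 | prenyl bromide (1-bromo-3-methylbut-2-ene) | CC(C)=CCBr | starting material
11 | trimethyl(6-methylhept-5-en-1-yn-1-yl)silane | CC(C)=CCCC#C[Si](C)(C)C | intermediate
12 | 6-methylhept-5-en-1-yne | CC(C)=CCCC#C | intermediate
13 | geraniol | CC(C)=CCC/C(C)=C/CO | intermediate
14 | geranyl bromide | CC(C)=CCC/C(C)=C/CBr | intermediate
15 | 1,5-dibromo-2,4-bis(methoxymethoxy)benzene | COCOc1cc(OCOC)c(Br)cc1Br | intermediate
16 | 1-bromo-5-[(2E)-3,7-dimethylocta-2,6-dien-1-yl]-2,4-bis(methoxymethoxy)benzene | CC(C)=CCC/C(C)=C/Cc1cc(Br)c(OCOC)cc1OCOC | intermediate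
17 | {5-[(2E)-3,7-dimethylocta-2,6-dien-1-yl]-2,4-bis(methoxymethoxy)phenyl}boronic acid | CC(C)=CCC/C(C)=C/Cc1cc(B(O)O)c(OCOC)cc1OCOC | intermediate
18 | (2S)-2-[5-geranyl-2,4-bis(methoxymethoxy)phenyl]-5,7-bis(methoxymethoxy)chroman-4-one | CC(C)=CCC/C(C)=C/Cc1cc([C@@H]2CC(=O)c3c(OCOC)cc(OCOC)cc3O2)c(OCOC)cc1OCOC | intermediate
19 | Kuwanon E | CC(C)=CCC/C(C)=C/Cc1cc([C@@H]2CC(=O)c3c(O)cc(O)cc3O2)c(O)cc1O | target

## Summary

**Total steps:** 15

**Longest linear sequence:** 8 steps (Steps 1–6, 14, 15; the geranyl arm, Steps 7–10, 12–15, is also 8).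

**Steps most likely to fail**

1. **Step 14 (asymmetric 1,4-addition).** The ortho-alkoxy, electron-rich boronic acid may protodeboronate or add slowly to the deactivated 5,7-dialkoxychromone, and the sense or level of induction may fall short. Fallback: switch to a chalcone route.
   - Formylate the aryllithium from 16 with DMF.
   - Convert 5 to the acetophenone (MeMgBr, then oxidation) and on to its tert-butyl β-keto ester.
   - Knoevenagel-condense the two, run a cinchona-thiourea-catalysed enantioselective oxa-Michael cyclisation, then decarboxylate.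

2. **Step 15 (global MOM removal).** Acid can epimerise C2 (the benzylic C–O bond is activated by the 2',4'-oxygens) or cyclise the 4'-OH onto the geranyl alkene. Fallback: deprotect at an achiral stage and set the stereocentre last. Remove the MOM groups from the corresponding chalcone, then close the ring on the free polyphenol, either with chalcone isomerase (which gives 2S) or non-selectively followed by preparative chiral-phase separation.

3. **Step 6 (oxidation/cyclisation, with the labile alcohol 7 from Step 5).** The electron-rich o-hydroxybenzylic alcohol may ionise or over-oxidise, and some 5-exo (aurone-type) closure is possible. Fallback: build the pyranone by the enaminone route. Add MeMgBr to 5, oxidise to 2-hydroxy-4,6-bis(MOMO)acetophenone, condense with DMF dimethyl acetal, and cyclise the enaminone with loss of dimethylamine under mild conditions.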